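Product cannot outrun its charge: alder, with 0.12 M of starting material in a volume that grows by half, cannot end above 0.0800 M. A computed curve needs a second limit beside this one, and I read it from two earlier runs.

| setting | south | west | alder | maple | larch | ash | birch |
|---|---|---|---|---|---|---|---|
| starting material | 0.11 M | 1.2 M | 0.12 M | 0.25 M | 0.50 M | 1.0 M | 2.0 M |
| coupling partner | 1.3 M (fed, over 8.0 h) | 1.3 M (fed, over 8.0 h) | 1.30 M (fed, over 8.0 h) | 1.30 M (fed, over 8.0 h) | 1.30 M (fed, over 8.0 h) | 1.30 M (fed, over 8.0 h) | 1.30 M (fed, over 8.0 h) |
| free catalyst | 20 mM | 20 mM | 20 mM | 20 mM | 20 mM | 20 mM | 20 mM |
| remark | run made earlier; the fed solution adds 0.50 times the starting volume | run made earlier; the fed solution adds 0.50 times the starting volume | the fed solution adds 0.50 times the starting volume | the fed solution adds 0.50 times the starting volume | the fed solution adds 0.50 times the starting volume | the fed solution adds 0.50 times the starting volume | the fed solution adds 0.50 times the starting volume |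
| time |  |  | 8.0 h | 8.0 h | 8.0 h | 8.0 h | 8.0 h |

- south (time / h: product / %): 0.667: 1.5; 1.33: 9.5; 2.50: 27.6; 4.00: 49.4; 8.00: 81.5
- west (time / h: product / %): 1.50: 1.2; 3.00: 2.8; 5.00: 5.7; 6.00: 6.8; 8.00: 8.8

(scatter of a reading: 0.3 percentage points)

- every charge counts on the volume at the start, and the solution that is fed holds the whole dose
- the numbers in the tables scatter by 0.3 percentage points (one standard deviation)
- "hardly changes" means that all values lie within two and a half points (for a concentration: within two and a half percent of the largest)

* [product] at the end for alder, maple, larch, ash, birch, in this order
* how that number moves from the first to the last of them (falls, then rises / hardly changes / rises all the way / falls all the way / rises, then falls)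

I define the clearing time as the charge of starting material divided by the steady rate of product formation, both per starting volume. South makes 0.0160 M h⁻¹ on its straight stretch, and west makes 0.0124 M h⁻¹ late in its run.

The ladder starts with the onset: south's straight stretch, drawn back to zero product, gives a lag of 0.676 h, shorter than the 8.0 h of dosing. Next comes south's clearing time, 6.88 h, also shorter than the dosing time, so south is bounded by its charge, with starting material as limiting reagent, and reads 81.5 % at the end. West's clearing time, 96.8 h, is 12.1 times the dosing time, so west is bounded by rate.

My reckoning follows from this. Alder, scaled from south's final yield, ends near 0.0652 M. Richer flasks clear too slowly to finish, so they should end at rate times the 7.32 h available, divided by the final volume. That gives 0.0781 M at south's rate, sinking towards 0.0605 M at west's. So I expect a rise, then a fall.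

The forecast gives 0.065 M, 0.087 M, 0.084 M, 0.077 M and 0.062 M, shape rises, then falls, on the ground that “high starting material mildly inhibits”. Its peak stands above mine.

The flasks end at 0.0644 M, 0.105 M, 0.117 M, 0.0798 M and 0.0317 M: rises, then falls, with larch highest.

    catalyst intermediate B → free catalyst + product (k = 19.0 h⁻¹)
    starting material + free catalyst → catalyst intermediate A (k = 22.0 M⁻¹ h⁻¹)
    coupling partner + catalyst intermediate A → catalyst intermediate B (k = 7.10 M⁻¹ h⁻¹)
    starting material + catalyst intermediate A → spent catalyst (k = 0.360 M⁻¹ h⁻¹)

Alder's clearing time at south's rate is 7.51 h, and alder holds 17 % of its starting material at 8.00 h. Ash's clearing time at west's rate is 80.6 h, yet at 80.0 h ash still holds 72.7 %, with >99.9 % of its catalyst as spent catalyst. At 4.00 h, the rate constant times concentration for starting material attacking catalyst intermediate A, taken over the same product for the coupling partner, is 7.81 % in ash. In alder the same ratio is 0.477 %, far smaller than in ash.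

(The readings are simulated on assumed constants; noise was put on by code.)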